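The data were computed with constants of no real substance.

The noon and midnight runs look unlike, yet the midnight charge is the noon charge less 60.0 mM of both starting material and coupling partner, and the questions can be reached through that shared difference.

| flask | starting material | coupling partner | free catalyst | time |
|---|---|---|---|---|
| noon | 100 mM | 80.0 mM | 8.00 mM |  |
| midnight | 40.0 mM | 20.0 mM | 8.00 mM |  |
| winter | 50.0 mM | 80.0 mM | 8.00 mM |  |
| spring | 100 mM | 80.0 mM | 4.00 mM |  |
| autumn | 100 mM | 80.0 mM | 8.00 mM | 27 h |

- Overall: starting material + coupling partner -> target, with free catalyst as catalyst.
- Constant volume, constant temperature.
- A reading of a species includes what of it is bound.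
- An order is taken over about fifteen percent of the charge, up and down.

1. apparent order in [coupling partner] of the starting rate, round the charge of the noon run (the rate where two percent of its starting material have turned into target)
2. apparent order in [starting material] of the starting rate, round the charge of the noon run (the rate where two percent of its starting material have turned into target) (one fixed amount of target, the same in the runs compared)
3. the midnight run starts with 60.0 mM less of starting material and of coupling partner than the noon run, and with no target. Compared where both hold the same amount of starting material, once fifteen percent of what the midnight run was charged with has turned into target, is the midnight run faster, slower or alike (within a tenth)?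
4. target in the autumn run at 27 h, as a share of the starting material charged

Each target made takes one of each, so in the noon run starting material minus coupling partner stands at 20.0 mM from start to end, and this constant difference is the excess E. The midnight run has the same E, 20.0 mM, so the noon run, having made 60.0 mM of target, holds the midnight amounts of starting material and coupling partner plus that target. If target and elapsed time leave the catalyst as it was, the two runs then proceed alike. E also gives the far end: coupling partner is the limiting reagent, so the noon charge ends at 80.0 mM of target, 80.0% of its starting material.

| run | time / h | [target] / mM |
|---|---|---|
| noon run | 0.18 | 7.0 |
| noon run | 0.40 | 16.9 |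
| noon run | 0.90 | 33.4 |
| noon run | 2.0 | 61.6 |
| noon run | 4.5 | 78.7 |
| midnight run | 0.18 | 1.9 |
| midnight run | 0.40 | 5.0 |
| midnight run | 0.90 | 11.0 |
| midnight run | 2.0 | 16.5 |
| midnight run | 4.5 | 20.0 |
| winter run | 0.18 | 3.8 |
| winter run | 0.40 | 7.3 |
| winter run | 0.90 | 17.1 |
| winter run | 2.0 | 30.7 |
| winter run | 4.5 | 44.1 |
| spring run | 0.18 | 0.7 |
| spring run | 0.40 | 1.7 |
| spring run | 0.90 | 0 |
| spring run | 2.0 | 0 |
| spring run | 4.5 | 0 |

(scatter of a reading: 0.8 mM)

Early on, the winter run reads about half the noon target at 0.90 h, so I take the order in starting material as one. Per starting material, the noon reading stands higher than the midnight reading at 0.40 h, and these two scattered readings give a chord order of 0.218 in coupling partner. A chord across that span does not give the slope at the noon charge, so I take that order as small, its sign unread.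

To join the ends, the noon reading at 2.0 h nearly matches the midnight reading at 0.18 h once 60.0 mM is subtracted. Shifted by that gap, the noon reading at 4.5 h falls at 2.68 h on the midnight clock and gives 18.7 mM, between the midnight readings 16.5 mM and 20.0 mM. So I expect alike, and 80.0% for the autumn run, which has the noon charge and 27 h to get there.

The forecast gives orders of 0.12 in coupling partner and 1 in starting material, a midnight run that is slower, and 80% in the autumn run, parting from this reckoning on the midnight run with the words “midnight is slower, which suggests mild product acceleration or catalyst loss”.

The flask gives orders of 0.99 in starting material and −0.20 in coupling partner, a midnight run that is alike (ratio 1.0), and 80.0% in the autumn run, the share that E allowed.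

free catalyst + starting material ⇌ catalyst-substrate complex (304.2 M⁻¹ h⁻¹, 100.1 h⁻¹); catalyst-substrate complex + coupling partner → target + free catalyst (5796 M⁻¹ h⁻¹); free catalyst + impurity → spent catalyst; free catalyst + coupling partner ⇌ idle catalyst-reagent complex, settled at all times (9.280 M⁻¹) In the midnight run, the same E allows 50.0% of its charge, and its target comes to that share at 26.6 h. The order in coupling partner at the noon charge is negative because free catalyst pairs with coupling partner as the idle catalyst-reagent complex, and with that pairing taken away the order becomes 0.23.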